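## Retrosynthetic overview

1. Ring B is the last carbocycle made. C6=C7(OMe) is removed as methoxyacetylene, which leaves the spiro-cyclobutenone ring D (C5, C10, C9, C8). Its extra C5–C8 bond is absent from the target; it stores the C5 configuration and supplies the strain that drives the ring expansion.
2. Enabling feature: C5 is quaternary, so the [4+2] product cannot aromatise. The C6 arm of ring B lies on the same face of oxolane ring A as the C4 CH2OH group, so a C4–CH2–O–Si(i-Pr)2–C6 tether (six-membered ring C) can deliver the ynol ether to the C5–C8 bond with fixed face and orientation. Silicon is removed together with all other silyl groups.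
3. Ring D comes from the ring A ketene (C5=C8=O) and ethyl vinyl ether by [2+2] on the open upper face, followed by loss of ethanol. The ketene comes from a C5-methylidene oxolane by hydroboration and oxidation.
4. Ring A closes when the C1 hydroxyl captures the C3 p-silyloxybenzyl cation. C1/C1′ come from an Evans glycolate aldol on a 2-substituted acrolein, and C3/C4 from an Evans syn aldol of a pentenoyl imide with O-silyl vanillin.
5. Ring order: A (step 14), temporary D (steps 18 and 19), then B together with temporary C (step 23). Ring C is cleaved in step 24.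

Key step: step 23

**Conventions.** Target locants are used throughout.
- Ring A is the oxolane C1–O2–C3–C4–C5. Ring B is C5–C10. C1′ is the aryloxy-bearing side-chain carbon.
- The lower face is the face of ring A that carries the C4 CH2O group and the C1 side chain. The upper face carries the C3 aryl group.
- ArT = 3-methoxy-4-(triisopropylsilyloxy)phenyl. ArP = 4-[3-(tert-butyldiphenylsilyloxy)propyl]-2-methoxyphenyl.
- TBS, TBDPS and TIPS are the usual silyl groups.

**Remark (assumption).** The C5–H configuration in 28–33 and the ethoxy-bearing carbon in 35 and 36 are erased in steps 18 and 19. Compounds 28–33 are drawn as expected from hydroboration on the upper face. The ethoxy carbon, and the new carbinol carbon of 11, are left undefined.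

## Route

Step 1
Reactants: 1 vanillin
Product: 2 3-methoxy-4-(triisopropylsilyloxy)benzaldehyde
Conditions: i-Pr3SiCl, imidazole, DMF, 25 °C
Reagents that add atoms: chlorotriisopropylsilane, CC(C)[Si](Cl)(C(C)C)C(C)C
Why: Standard phenol silylation; the bulky aryl silyl ether should survive boranes, hydrides, mild acid and amine bases and is removed only in the last step.

Step 2
Reactants: 3 (4S)-4-benzyl-1,3-oxazolidin-2-one; 4 pent-4-enoyl chloride
Product: 5 (4S)-4-benzyl-3-(pent-4-enoyl)-1,3-oxazolidin-2-one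
Conditions: Et3N, 4-(dimethylamino)pyridine (cat.), CH2Cl2, 0 to 25 °C
Reagents that add atoms: none
Why: Nucleophile-catalysed N-acylation of an oxazolidinone with an acid chloride is routine and touches no stereocentre.

Step 3
Reactants: 5 pentenoyl imide; 2 aldehyde
Product: 8 syn-aldol imide (4S)-4-benzyl-3-[(2S)-2-{(S)-hydroxy(ArT)methyl}pent-4-enoyl]-1,3-oxazolidin-2-one, via boron enolate 6 (not isolated), via boron aldolate 7 (not isolated)
Conditions: Bu2BOTf, Et3N, CH2Cl2, −78 to 0 °C; 2, −78 to 0 °C; pH 7 buffer, MeOH, H2O2, 0 °C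
Reagents that add atoms: dibutylboron triflate, CCCCB(CCCC)OS(=O)(=O)C(F)(F)F (boron of 6 and 7 only)
Why: Evans syn aldol, in which the (Z)-boron enolate reacts through a chair transition state on the face away from the benzyl group and sets C4 and the C3–O centre together.

Step 4
Reactants: 8 syn-aldol imide
Product: 9 (1S,2R)-1-ArT-2-(prop-2-enyl)propane-1,3-diol
Conditions: LiBH4, MeOH (1 equiv), THF, 0 °C
Reagents that add atoms: none
Why: Reductive removal of the auxiliary turns the imide carbonyl into the C4 CH2OH group without touching either stereocentre.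

Step 5
Reactants: 9 diol
Product: 10 (4S,5R)-4-ArT-2,2-dimethyl-5-(prop-2-enyl)-1,3-dioxane
Conditions: 2,2-dimethoxypropane, pyridinium p-toluenesulfonate (cat.), CH2Cl2, 25 °C
Reagents that add atoms: 2,2-dimethoxypropane, COC(C)(C)OC
Why: Acid-catalysed transketalisation masks the C3 and C4 oxygens in one group, which step 14 releases again in a productive way.

Step 6
Reactants: 10 allyl dioxane
Product: 12 [(4S,5R)-4-ArT-2,2-dimethyl-1,3-dioxan-5-yl]acetaldehyde, via vicinal diol 11 (not isolated)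
Conditions: OsO4 (cat.), NaIO4, 2,6-lutidine, dioxane/H2O, 25 °C
Reagents that add atoms: OsO4, O=[Os](=O)(=O)=O; NaIO4, [Na+].[O-]I(=O)(=O)=O
Why: Lemieux–Johnson cleavage (dihydroxylation, then glycol cleavage) is preferred to ozone to spare the electron-rich arene, and the lutidine buffer protects the acetonide.

Step 7
Reactants: 12 aldehyde
Product: 13 2-[(4S,5R)-4-ArT-2,2-dimethyl-1,3-dioxan-5-yl]prop-2-enal
Conditions: 37% aq. CH2O, pyrrolidine (cat.), propionic acid (cat.), i-PrOH, 45 °C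
Reagents that add atoms: formaldehyde, C=O
Why: Amine-catalysed Mannich condensation and elimination (α-methylenation of an aldehyde) adds the carbon that becomes C8 and gives a non-enolisable enal for the next aldol.

Step 8
Reactants: 14 dihydroconiferyl alcohol (4-(3-hydroxypropyl)-2-methoxyphenol)
Product: 15 4-[3-(tert-butyldiphenylsilyloxy)propyl]-2-methoxyphenol
Conditions: t-BuPh2SiCl (1.0 equiv), imidazole, CH2Cl2, 0 °C
Reagents that add atoms: tert-butylchlorodiphenylsilane, CC(C)(C)[Si](Cl)(c1ccccc1)c1ccccc1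
Why: The unhindered primary alcohol should be silylated faster than the hydrogen-bonded phenol flanked by methoxy.

Step 9
Reactants: 15 phenol; 16 bromoacetic acid
Product: 17 (ArP-oxy)acetic acid
Conditions: NaH (3 equiv), THF, 0 to 60 °C; dilute HCl work-up
Reagents that add atoms: none
Why: Williamson ether synthesis of the sodium phenoxide with sodium bromoacetate gives the aryloxyacetic acid directly.

Step 10
Reactants: 17 aryloxyacetic acid; 18 (4R)-4-benzyl-1,3-oxazolidin-2-one
Product: 20 (4R)-4-benzyl-3-[(ArP-oxy)acetyl]-1,3-oxazolidin-2-one, via mixed pivalic anhydride 19 (not isolated)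
Conditions: t-BuCOCl, Et3N, THF, −20 °C; 18, LiCl, 25 °C
Reagents that add atoms: pivaloyl chloride, CC(C)(C)C(=O)Cl (acyl group of 19 only)
Why: In the mixed-anhydride acylation the oxazolidinone should attack the less hindered aryloxyacetyl carbonyl.

Step 11
Reactants: 20 glycolate imide; 13 enal
Product: 23 (4R)-4-benzyl-3-[(2R,3S)-2-(ArP-oxy)-3-hydroxy-4-{(4S,5R)-4-ArT-2,2-dimethyl-1,3-dioxan-5-yl}pent-4-enoyl]-1,3-oxazolidin-2-one, via boron enolate 21 (not isolated), via boron aldolate 22 (not isolated)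
Conditions: Bu2BOTf, Et3N, CH2Cl2, −78 to 0 °C; 13, −78 to 0 °C; pH 7 buffer, MeOH, H2O2, 0 °C
Reagents that add atoms: dibutylboron triflate, CCCCB(CCCC)OS(=O)(=O)C(F)(F)F (boron of 21 and 22 only)
Why: Evans glycolate syn aldol, in which the (R)-auxiliary should override the remote C4 centre and set C1 and C1′ in the syn (threo) relation of the target.

Step 12
Reactants: 23 glycolate aldol imide
Product: 24 (2S,3S)-2-(ArP-oxy)-4-[(4S,5R)-4-ArT-2,2-dimethyl-1,3-dioxan-5-yl]pent-4-ene-1,3-diol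
Conditions: LiBH4, MeOH (1 equiv), THF, 0 °C
Reagents that add atoms: none
Why: Reductive removal of the auxiliary gives the C2′ CH2OH group and leaves silyl ethers, acetonide and alkene untouched.

Step 13
Reactants: 24 diol
Product: 25 (2S,3S)-1-(tert-butyldiphenylsilyloxy)-2-(ArP-oxy)-4-[(4S,5R)-4-ArT-2,2-dimethyl-1,3-dioxan-5-yl]pent-4-en-3-ol
Conditions: t-BuPh2SiCl (1.05 equiv), imidazole, CH2Cl2, 0 °C
Reagents that add atoms: tert-butylchlorodiphenylsilane, CC(C)(C)[Si](Cl)(c1ccccc1)c1ccccc1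
Why: The bulky silyl chloride should select the primary hydroxyl over the flanked secondary allylic C1 hydroxyl, which stays free as the ring-closing nucleophile.

Step 14
Reactants: 25 allylic alcohol
Product: 26 {(2S,3R,5S)-2-ArT-5-[(1S)-2-(tert-butyldiphenylsilyloxy)-1-(ArP-oxy)ethyl]-4-methylideneoxolan-3-yl}methanol
Conditions: camphor-10-sulfonic acid (cat.), CH2Cl2/MeOH 20:1, 0 to 25 °C
Reagents that add atoms: none
Why: Acid opens the acetonide at the p-silyloxybenzylic C3–O bond and the C1 hydroxyl captures the cation 5-exo (cationic cycloetherification as used for tetrahydrofuran lignans); because the capture is reversible the aryl group should settle trans to the C4 substituent.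

Step 15
Reactants: 26 primary alcohol
Product: 27 TBS ether of 26 at the C4 CH2OH group
Conditions: t-BuMe2SiCl, imidazole, DMF, 25 °C
Reagents that add atoms: tert-butylchlorodimethylsilane, CC(C)(C)[Si](C)(C)Cl
Why: Routine silylation gives the one silyl ether that mild acidic fluoride can later remove selectively.

Step 16
Reactants: 27 methylidene oxolane
Product: 29 primary alcohol (27 with H on the upper face and CH2OH on the lower face at C5 in place of the methylidene group), via B-alkyl-9-BBN 28 (not isolated)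
Conditions: 9-BBN, THF, 25 to 50 °C; NaBO3·4H2O, THF/H2O, 25 °C
Reagents that add atoms: 9-borabicyclo[3.3.1]nonane, C1CC2CCCC(C1)B2 (boron of 28 only); sodium perborate, [Na+].[O-]OB=O
Why: Anti-Markovnikov hydroboration–oxidation places boron on the unhindered CH2 terminus, and perborate spares the aryl silyl ether.

Step 17
Reactants: 29 primary alcohol
Product: 31 oxolane-C5-carboxylic acid (29 with CO2H in place of CH2OH), via aldehyde 30 (not isolated)
Conditions: 2,2,6,6-tetramethylpiperidin-1-oxyl (cat.), PhI(OAc)2, MeCN/H2O, 25 °C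
Reagents that add atoms: water, O
Why: Oxoammonium-catalysed oxidation runs through the aldehyde hydrate to the acid under nearly neutral conditions that the silyl ethers and aryl ethers tolerate.

Step 18
Reactants: 31 acid; 32 ethyl vinyl ether
Product: 35 (4S,5S,7S,8R)-3-ethoxy-7-ArT-8-(TBS-oxymethyl)-5-[(1S)-2-(TBDPS-oxy)-1-(ArP-oxy)ethyl]-6-oxaspiro[3.4]octan-1-one, via acid chloride 33 (not isolated), via ketene 34 (not isolated)
Conditions: 1-chloro-N,N,2-trimethylprop-1-en-1-amine, CH2Cl2, 0 °C; concentrate; 32 (excess), Et3N, MeCN, 80 °C, sealed tube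
Reagents that add atoms: 1-chloro-N,N,2-trimethylprop-1-en-1-amine, CC(C)=C(Cl)N(C)C (chlorine of 33 only)
Why: In the thermal ketene–enol ether [2+2] the ketene carbonyl carbon bonds to the CH2 terminus and the new C5–C10 bond should form on the upper face, anti to both flanking substituents, which leaves the acyl carbon C8 on the lower face and so sets C5.

Step 19
Reactants: 35 ethoxycyclobutanone
Product: 37 (4R,5S,7S,8R)-7-ArT-8-(TBS-oxymethyl)-5-[(1S)-2-(TBDPS-oxy)-1-(ArP-oxy)ethyl]-6-oxaspiro[3.4]oct-2-en-1-one, via lithium enolate 36 (not isolated)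
Conditions: LiN(SiMe3)2 (1.05 equiv), THF, −78 to −20 °C; Me3SiCl, −78 °C
Reagents that add atoms: LiN(SiMe3)2, [Li]N([Si](C)(C)C)[Si](C)(C)C (lithium of 36 only)
Why: E1cB loss of ethoxide from the only possible enolate gives the enone, and capping the ethoxide as its silyl ether prevents re-addition to the strained ring.

Step 20
Reactants: 37 cyclobutenone TBS ether
Product: 38 cyclobutenone alcohol (37 with free C4 CH2OH)
Conditions: HF·pyridine, pyridine, THF, 0 °C
Reagents that add atoms: none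
Why: Acidic fluoride cleaves a primary alkyl TBS ether much faster than TBDPS ethers or an aryl TIPS ether; 38 is carried on at once to avoid attack of its hydroxyl on the strained carbonyl.

Step 21
Reactants: 39 chloroacetaldehyde dimethyl acetal
Product: 41 methoxyacetylene, via sodium methoxyacetylide 40 (not isolated)
Conditions: NaNH2 (3 equiv), liquid NH3, −33 °C; saturated aq. NaCl, distil
Reagents that add atoms: NaNH2, [Na+].[NH2-] (sodium of 40 only)
Why: Successive base-induced loss of HCl and methanol is the standard route from chloroacetals to alkoxyacetylenes.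

Step 22
Reactants: 41 methoxyacetylene; 42 dichlorodiisopropylsilane; 38 cyclobutenone alcohol
Product: 45 cyclobutenone 38 with its C4 CH2OH group as the diisopropyl(methoxyethynyl)silyl ether, via lithium methoxyacetylide 43 (not isolated), via chlorodiisopropyl(methoxyethynyl)silane 44 (not isolated)
Conditions: n-BuLi, THF, −78 °C; 42 (1.0 equiv), −78 to 0 °C; 38, imidazole, CH2Cl2, 0 °C
Reagents that add atoms: n-butyllithium, [Li]CCCC (lithium of 43 only)
Why: Stepwise substitution at silicon works because the second chloride of the hindered dichlorosilane reacts far more slowly with the acetylide than the first, and it is then displaced by the primary alcohol.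

Step 23
Reactants: 45 tethered cyclobutenone
Product: 47 silicon-bridged dienone (protected target skeleton with C6 bonded to Si(i-Pr)2 that is also bonded to the C4 CH2O oxygen), via nickelacyclopentenone 46 (not isolated)
Conditions: Ni(cod)2 (20 mol %), PPh3 (40 mol %), toluene (0.01 M), 25 to 60 °C
Reagents that add atoms: Ni(cod)2, [Ni].C1=CCCC=CCC1.C1=CCCC=CCC1 (nickel of 46 only; 47 is an isomer of 45)
Why: Proposed new method: zerovalent nickel, held on the lower face by the tethered ynol ether, should add oxidatively into the strained acyl–C5 bond (C8–C5) to give nickelacycle 46, the alkyne then inserts (acyl to the methoxy-bearing carbon, nickel to the silyl-bearing carbon), and reductive elimination joins the silyl-bearing carbon to C5, so that C8–C7 and C6–C5 are made in one turnover. The closest known reaction types are the Ni(cod)2-catalysed [4+2] union of cyclobutenones with alkynes to phenols and the rhodium-catalysed cut-and-sew of cyclobutanones with tethered alkynes; new here are a 4,4-disubstituted spiro substrate, which cannot tautomerise and must stop at the cross-conjugated dienone, and a silyl ynol ether as the two-carbon partner. Ring B closes by two-carbon expansion of ring D (formal [4+2], driven by release of cyclobutenone strain), and ring C (1,2-oxasilinane) closes 6-exo-dig at the proximal alkyne carbon. C5 is the only stereocentre touched: nickel replaces the acyl carbon on the lower face with retention, and the CH2–O–Si link from C4, which lies on that same face, allows C6 to be delivered only there. The step needs an orientation opposite to the normal polarity of an ynol ether, and the tether secures it because the reversed orientation would require a bridged seven-membered ring with a bridgehead alkene; the internal, silyl-capped, intramolecular alkyne also suppresses nickel-induced alkyne oligomerisation. β-Hydride loss from 46 is disfavoured because H4 and H1 both point to the upper face, anti to nickel.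

Step 24
Reactants: 47 silicon-bridged dienone
Product: 48 target (1S,3S,4R,5S)-3-(4-hydroxy-3-methoxyphenyl)-4-(hydroxymethyl)-1-{(1S)-2-hydroxy-1-[4-(3-hydroxypropyl)-2-methoxyphenoxy]ethyl}-7-methoxy-2-oxaspiro[4.5]deca-6,9-dien-8-one
Conditions: Bu4NF (excess), AcOH (equimolar to fluoride), THF, 0 to 25 °C
Reagents that add atoms: none
Why: Fluoride cleaves all O–Si bonds, and the resulting alkenyl(fluoro)silane should undergo the known fluoride-induced protodesilylation of heteroatom-substituted alkenylsilanes, helped here by proton delivery to the enol-ether β-carbon C6, while the acetate buffer protects the dienone.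

## Compound list

1 | vanillin | COc1cc(C=O)ccc1O | starting material
2 | 3-methoxy-4-(triisopropylsilyloxy)benzaldehyde | COc1cc(C=O)ccc1O[Si](C(C)C)(C(C)C)C(C)C | intermediate
3 | (4S)-4-benzyl-1,3-oxazolidin-2-one | O=C1N[C@@H](Cc2ccccc2)CO1 | starting material
4 | pent-4-enoyl chloride | C=CCCC(=O)Cl | starting material
5 | (4S)-4-benzyl-3-(pent-4-enoyl)-1,3-oxazolidin-2-one | C=CCCC(=O)N1C(=O)OC[C@@H]1Cc1ccccc1 | intermediate
6 | (Z)-dibutylboron enolate of 5 | C=CC/C=C(\OB(CCCC)CCCC)N1C(=O)OC[C@@H]1Cc1ccccc1 | intermediate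
7 | dibutylboron aldolate of 8 | C=CC[C@H](C(=O)N1C(=O)OC[C@@H]1Cc1ccccc1)[C@@H](c1ccc(O[Si](C(C)C)(C(C)C)C(C)C)c(OC)c1)OB(CCCC)CCCC | intermediate
8 | syn-aldol imide (2S,3S) | C=CC[C@H](C(=O)N1C(=O)OC[C@@H]1Cc1ccccc1)[C@@H](c1ccc(O[Si](C(C)C)(C(C)C)C(C)C)c(OC)c1)O | intermediate
9 | (1S,2R)-1-ArT-2-(prop-2-enyl)propane-1,3-diol | C=CC[C@H](CO)[C@@H](c1ccc(O[Si](C(C)C)(C(C)C)C(C)C)c(OC)c1)O | intermediate
10 | (4S,5R)-4-ArT-2,2-dimethyl-5-(prop-2-enyl)-1,3-dioxane | C=CC[C@@H]1COC(C)(C)O[C@@H]1c2ccc(O[Si](C(C)C)(C(C)C)C(C)C)c(OC)c2 | intermediate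
11 | vicinal diol from 10 (carbinol epimers) | OCC(O)C[C@@H]1COC(C)(C)O[C@@H]1c2ccc(O[Si](C(C)C)(C(C)C)C(C)C)c(OC)c2 | intermediate
12 | [(4S,5R)-4-ArT-2,2-dimethyl-1,3-dioxan-5-yl]acetaldehyde | O=CC[C@@H]1COC(C)(C)O[C@@H]1c2ccc(O[Si](C(C)C)(C(C)C)C(C)C)c(OC)c2 | intermediate
13 | 2-[(4S,5R)-4-ArT-2,2-dimethyl-1,3-dioxan-5-yl]prop-2-enal | C=C(C=O)[C@@H]1COC(C)(C)O[C@@H]1c2ccc(O[Si](C(C)C)(C(C)C)C(C)C)c(OC)c2 | intermediate
14 | dihydroconiferyl alcohol | COc1cc(CCCO)ccc1O | starting material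
15 | 4-[3-(tert-butyldiphenylsilyloxy)propyl]-2-methoxyphenol | COc1cc(CCCO[Si](c2ccccc2)(c2ccccc2)C(C)(C)C)ccc1O | intermediate
16 | bromoacetic acid | OC(=O)CBr | starting material
17 | (ArP-oxy)acetic acid | COc1cc(CCCO[Si](c2ccccc2)(c2ccccc2)C(C)(C)C)ccc1OCC(=O)O | intermediate
18 | (4R)-4-benzyl-1,3-oxazolidin-2-one | O=C1N[C@H](Cc2ccccc2)CO1 | starting material
19 | mixed pivalic anhydride of 17 | COc1cc(CCCO[Si](c2ccccc2)(c2ccccc2)C(C)(C)C)ccc1OCC(=O)OC(=O)C(C)(C)C | intermediate
20 | (4R)-4-benzyl-3-[(ArP-oxy)acetyl]-1,3-oxazolidin-2-one | COc1cc(CCCO[Si](c2ccccc2)(c2ccccc2)C(C)(C)C)ccc1OCC(=O)N1C(=O)OC[C@H]1Cc1ccccc1 | intermediate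
21 | (Z)-dibutylboron enolate of 20 | COc1cc(CCCO[Si](c2ccccc2)(c2ccccc2)C(C)(C)C)ccc1O/C=C(\OB(CCCC)CCCC)N1C(=O)OC[C@H]1Cc1ccccc1 | intermediate
22 | dibutylboron aldolate of 23 | CCCCB(CCCC)O[C@@H](C(=C)[C@@H]1COC(C)(C)O[C@@H]1c2ccc(O[Si](C(C)C)(C(C)C)C(C)C)c(OC)c2)[C@H](C(=O)N1C(=O)OC[C@H]1Cc1ccccc1)Oc1ccc(CCCO[Si](c2ccccc2)(c2ccccc2)C(C)(C)C)cc1OC | intermediate
23 | glycolate syn-aldol imide (2R,3S) | O[C@@H](C(=C)[C@@H]1COC(C)(C)O[C@@H]1c2ccc(O[Si](C(C)C)(C(C)C)C(C)C)c(OC)c2)[C@H](C(=O)N1C(=O)OC[C@H]1Cc1ccccc1)Oc1ccc(CCCO[Si](c2ccccc2)(c2ccccc2)C(C)(C)C)cc1OC | intermediate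
24 | (2S,3S)-1,3-diol | O[C@@H](C(=C)[C@@H]1COC(C)(C)O[C@@H]1c2ccc(O[Si](C(C)C)(C(C)C)C(C)C)c(OC)c2)[C@H](CO)Oc1ccc(CCCO[Si](c2ccccc2)(c2ccccc2)C(C)(C)C)cc1OC | intermediate
25 | primary TBDPS ether of 24 | O[C@@H](C(=C)[C@@H]1COC(C)(C)O[C@@H]1c2ccc(O[Si](C(C)C)(C(C)C)C(C)C)c(OC)c2)[C@H](CO[Si](c1ccccc1)(c1ccccc1)C(C)(C)C)Oc1ccc(CCCO[Si](c2ccccc2)(c2ccccc2)C(C)(C)C)cc1OC | intermediate
26 | methylidene oxolane alcohol | C=C1[C@H](CO)[C@@H](c2ccc(O[Si](C(C)C)(C(C)C)C(C)C)c(OC)c2)O[C@@H]1[C@H](CO[Si](c2ccccc2)(c2ccccc2)C(C)(C)C)Oc2ccc(CCCO[Si](c3ccccc3)(c3ccccc3)C(C)(C)C)cc2OC | intermediate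
27 | TBS ether of 26 | C=C1[C@H](CO[Si](C)(C)C(C)(C)C)[C@@H](c2ccc(O[Si](C(C)C)(C(C)C)C(C)C)c(OC)c2)O[C@@H]1[C@H](CO[Si](c2ccccc2)(c2ccccc2)C(C)(C)C)Oc2ccc(CCCO[Si](c3ccccc3)(c3ccccc3)C(C)(C)C)cc2OC | intermediate
28 | B-alkyl-9-BBN from 27 | C1CC2CCCC(C1)B2C[C@@H]1[C@H](CO[Si](C)(C)C(C)(C)C)[C@@H](c2ccc(O[Si](C(C)C)(C(C)C)C(C)C)c(OC)c2)O[C@@H]1[C@H](CO[Si](c2ccccc2)(c2ccccc2)C(C)(C)C)Oc2ccc(CCCO[Si](c3ccccc3)(c3ccccc3)C(C)(C)C)cc2OC | intermediate
29 | C5 hydroxymethyl oxolane | OC[C@@H]1[C@H](CO[Si](C)(C)C(C)(C)C)[C@@H](c2ccc(O[Si](C(C)C)(C(C)C)C(C)C)c(OC)c2)O[C@@H]1[C@H](CO[Si](c2ccccc2)(c2ccccc2)C(C)(C)C)Oc2ccc(CCCO[Si](c3ccccc3)(c3ccccc3)C(C)(C)C)cc2OC | intermediate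
30 | C5 carbaldehyde | O=C[C@@H]1[C@H](CO[Si](C)(C)C(C)(C)C)[C@@H](c2ccc(O[Si](C(C)C)(C(C)C)C(C)C)c(OC)c2)O[C@@H]1[C@H](CO[Si](c2ccccc2)(c2ccccc2)C(C)(C)C)Oc2ccc(CCCO[Si](c3ccccc3)(c3ccccc3)C(C)(C)C)cc2OC | intermediate
31 | C5 carboxylic acid | OC(=O)[C@@H]1[C@H](CO[Si](C)(C)C(C)(C)C)[C@@H](c2ccc(O[Si](C(C)C)(C(C)C)C(C)C)c(OC)c2)O[C@@H]1[C@H](CO[Si](c2ccccc2)(c2ccccc2)C(C)(C)C)Oc2ccc(CCCO[Si](c3ccccc3)(c3ccccc3)C(C)(C)C)cc2OC | intermediate
32 | ethyl vinyl ether | C=COCC | starting material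
33 | C5 carbonyl chloride | ClC(=O)[C@@H]1[C@H](CO[Si](C)(C)C(C)(C)C)[C@@H](c2ccc(O[Si](C(C)C)(C(C)C)C(C)C)c(OC)c2)O[C@@H]1[C@H](CO[Si](c2ccccc2)(c2ccccc2)C(C)(C)C)Oc2ccc(CCCO[Si](c3ccccc3)(c3ccccc3)C(C)(C)C)cc2OC | intermediate
34 | oxolanylidene ketene | O=C=C1[C@H](CO[Si](C)(C)C(C)(C)C)[C@@H](c2ccc(O[Si](C(C)C)(C(C)C)C(C)C)c(OC)c2)O[C@@H]1[C@H](CO[Si](c2ccccc2)(c2ccccc2)C(C)(C)C)Oc2ccc(CCCO[Si](c3ccccc3)(c3ccccc3)C(C)(C)C)cc2OC | intermediate
35 | spiro 3-ethoxycyclobutanone (C=O on lower face) | O=C1CC(OCC)[C@]12[C@H](CO[Si](C)(C)C(C)(C)C)[C@@H](c3ccc(O[Si](C(C)C)(C(C)C)C(C)C)c(OC)c3)O[C@@H]2[C@H](CO[Si](c3ccccc3)(c3ccccc3)C(C)(C)C)Oc3ccc(CCCO[Si](c4ccccc4)(c4ccccc4)C(C)(C)C)cc3OC | intermediate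
36 | lithium enolate of 35 | [Li]OC1=CC(OCC)[C@]12[C@H](CO[Si](C)(C)C(C)(C)C)[C@@H](c3ccc(O[Si](C(C)C)(C(C)C)C(C)C)c(OC)c3)O[C@@H]2[C@H](CO[Si](c3ccccc3)(c3ccccc3)C(C)(C)C)Oc3ccc(CCCO[Si](c4ccccc4)(c4ccccc4)C(C)(C)C)cc3OC | intermediate
37 | spiro cyclobutenone TBS ether | O=C1C=C[C@]12[C@H](CO[Si](C)(C)C(C)(C)C)[C@@H](c3ccc(O[Si](C(C)C)(C(C)C)C(C)C)c(OC)c3)O[C@@H]2[C@H](CO[Si](c3ccccc3)(c3ccccc3)C(C)(C)C)Oc3ccc(CCCO[Si](c4ccccc4)(c4ccccc4)C(C)(C)C)cc3OC | intermediate
38 | spiro cyclobutenone alcohol | O=C1C=C[C@]12[C@H](CO)[C@@H](c3ccc(O[Si](C(C)C)(C(C)C)C(C)C)c(OC)c3)O[C@@H]2[C@H](CO[Si](c3ccccc3)(c3ccccc3)C(C)(C)C)Oc3ccc(CCCO[Si](c4ccccc4)(c4ccccc4)C(C)(C)C)cc3OC | intermediate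
39 | chloroacetaldehyde dimethyl acetal | COC(CCl)OC | starting material
40 | sodium methoxyacetylide | [Na+].[C-]#COC | intermediate
41 | methoxyacetylene | C#COC | intermediate
42 | dichlorodiisopropylsilane | CC(C)[Si](Cl)(Cl)C(C)C | starting material
43 | lithium methoxyacetylide | [Li]C#COC | intermediate
44 | chlorodiisopropyl(methoxyethynyl)silane | COC#C[Si](Cl)(C(C)C)C(C)C | intermediate
45 | tethered cyclobutenone | O=C1C=C[C@]12[C@H](CO[Si](C(C)C)(C(C)C)C#COC)[C@@H](c3ccc(O[Si](C(C)C)(C(C)C)C(C)C)c(OC)c3)O[C@@H]2[C@H](CO[Si](c3ccccc3)(c3ccccc3)C(C)(C)C)Oc3ccc(CCCO[Si](c4ccccc4)(c4ccccc4)C(C)(C)C)cc3OC | intermediate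
46 | nickelacyclopentenone (phosphines omitted) | O=C1C=C[C@@]2([Ni]1)[C@H](CO[Si](C(C)C)(C(C)C)C#COC)[C@@H](c3ccc(O[Si](C(C)C)(C(C)C)C(C)C)c(OC)c3)O[C@@H]2[C@H](CO[Si](c3ccccc3)(c3ccccc3)C(C)(C)C)Oc3ccc(CCCO[Si](c4ccccc4)(c4ccccc4)C(C)(C)C)cc3OC | intermediate
47 | silicon-bridged dienone | COC1=C3[C@]2(C=CC1=O)[C@H](CO[Si]3(C(C)C)C(C)C)[C@@H](c4ccc(O[Si](C(C)C)(C(C)C)C(C)C)c(OC)c4)O[C@@H]2[C@H](CO[Si](c4ccccc4)(c4ccccc4)C(C)(C)C)Oc4ccc(CCCO[Si](c5ccccc5)(c5ccccc5)C(C)(C)C)cc4OC | intermediate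
48 | CNP0252711.1 | COC1=C[C@]2(C=CC1=O)[C@H](CO)[C@@H](c1ccc(O)c(OC)c1)O[C@@H]2[C@H](CO)Oc1ccc(CCCO)cc1OC | target

## Step count

Total steps: 24. Longest linear sequence: 19 (steps 1, 3–7, 11–20, 22–24).

## Steps most likely to fail

**Step 23.** Several processes could stop the reaction:
- slow insertion of nickel into the hindered acyl–C5 bond;
- decarbonylation of the nickelacycle;
- sequestration of zerovalent nickel by the dienone product;
- consumption of the ynol ether by oligomerisation.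

The fallback uses only known chemistry. It sets out from alcohol 29 and comes back at target 48. Alcohol 29 would be oxidised with Dess–Martin periodinane to aldehyde 30, which is isolated this time. A DBU-catalysed Michael addition of 30 to 1-methoxybut-3-en-2-one is expected on the less hindered upper face of the enolate. It would give the keto aldehyde F1, with the formyl group left on the lower face. Intramolecular aldol condensation of the methoxymethyl ketone carbon onto the formyl group (piperidinium acetate, toluene, heat) completes a Robinson annulation to the spiro 2-methoxycyclohexenone F2, in which the methoxy-bearing arm already stands on the lower face. Dehydrogenation with IBX (DMSO, 70 °C) would give the fully silylated dienone F3. Bu4NF/AcOH then removes the four silyl ethers to give 48.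

**Step 18.** Three processes could interfere:
- ketene dimerisation outrunning the cycloaddition at the doubly flanked carbon;
- insufficient facial selectivity;
- base-induced opening of ring A during dehydrochlorination.

The fallback sets out from acid 31 and comes back at cyclobutenone 37, so that steps 18 and 19 are both bypassed. Acid 31 would be coupled with dimethylamine (EDC, HOBt, i-Pr2NEt) to give the dimethylamide F4. Activation with Tf2O and 2,4,6-collidine in 1,2-dichloroethane gives the far more electrophilic keteniminium triflate F5. This species is known to undergo [2+2] cycloaddition with acetylene itself, again expected on the upper face, to give the cyclobuteniminium triflate F6. Hydrolysis with aqueous NaHCO3 would deliver 37 directly.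

**Step 24.** The C6–Si bond may resist cleavage while the O–Si bonds fall. Alternatively, the basic medium may trigger oxa-Michael addition of the freed hydroxyl groups to the dienone.

The fallback sets out from 47 and comes back at 48. It replaces nucleophilic activation at silicon by an electrophilic ipso-protodesilylation, carried out before any hydroxyl is freed. Trifluoroacetic acid (2 equiv) in wet CH2Cl2 at −20 °C should protonate the enol ether at C6. The resulting C7 cation is stabilised by the methoxy group and by the β-silicon, and it loses silicon to water. This gives the ring-C-opened silanol F7. HF·pyridine in THF then removes all O-silyl groups under acidic conditions to give 48.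

## Further compounds

F1 | step 23 | keto aldehyde (C5: CHO on lower face, 4-methoxy-3-oxobutyl on upper face) | O=C[C@]1(CCC(=O)COC)[C@H](CO[Si](C)(C)C(C)(C)C)[C@@H](c2ccc(O[Si](C(C)C)(C(C)C)C(C)C)c(OC)c2)O[C@@H]1[C@H](CO[Si](c2ccccc2)(c2ccccc2)C(C)(C)C)Oc2ccc(CCCO[Si](c3ccccc3)(c3ccccc3)C(C)(C)C)cc2OC
F2 | step 23 | spiro 2-methoxycyclohex-2-enone | COC1=C[C@]2(CCC1=O)[C@H](CO[Si](C)(C)C(C)(C)C)[C@@H](c3ccc(O[Si](C(C)C)(C(C)C)C(C)C)c(OC)c3)O[C@@H]2[C@H](CO[Si](c3ccccc3)(c3ccccc3)C(C)(C)C)Oc3ccc(CCCO[Si](c4ccccc4)(c4ccccc4)C(C)(C)C)cc3OC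
F3 | step 23 | fully silylated dienone | COC1=C[C@]2(C=CC1=O)[C@H](CO[Si](C)(C)C(C)(C)C)[C@@H](c3ccc(O[Si](C(C)C)(C(C)C)C(C)C)c(OC)c3)O[C@@H]2[C@H](CO[Si](c3ccccc3)(c3ccccc3)C(C)(C)C)Oc3ccc(CCCO[Si](c4ccccc4)(c4ccccc4)C(C)(C)C)cc3OC
F4 | step 18 | N,N-dimethylamide of 31 | CN(C)C(=O)[C@@H]1[C@H](CO[Si](C)(C)C(C)(C)C)[C@@H](c2ccc(O[Si](C(C)C)(C(C)C)C(C)C)c(OC)c2)O[C@@H]1[C@H](CO[Si](c2ccccc2)(c2ccccc2)C(C)(C)C)Oc2ccc(CCCO[Si](c3ccccc3)(c3ccccc3)C(C)(C)C)cc2OC
F5 | step 18 | keteniminium triflate | C[N+](C)=C=C1[C@H](CO[Si](C)(C)C(C)(C)C)[C@@H](c2ccc(O[Si](C(C)C)(C(C)C)C(C)C)c(OC)c2)O[C@@H]1[C@H](CO[Si](c2ccccc2)(c2ccccc2)C(C)(C)C)Oc2ccc(CCCO[Si](c3ccccc3)(c3ccccc3)C(C)(C)C)cc2OC.[O-]S(=O)(=O)C(F)(F)F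
F6 | step 18 | cyclobuteniminium triflate | C[N+](C)=C1C=C[C@]12[C@H](CO[Si](C)(C)C(C)(C)C)[C@@H](c3ccc(O[Si](C(C)C)(C(C)C)C(C)C)c(OC)c3)O[C@@H]2[C@H](CO[Si](c3ccccc3)(c3ccccc3)C(C)(C)C)Oc3ccc(CCCO[Si](c4ccccc4)(c4ccccc4)C(C)(C)C)cc3OC.[O-]S(=O)(=O)C(F)(F)F
F7 | step 24 | dienone with C4 CH2O–Si(i-Pr)2OH (silanol) | COC1=C[C@]2(C=CC1=O)[C@H](CO[Si](O)(C(C)C)C(C)C)[C@@H](c3ccc(O[Si](C(C)C)(C(C)C)C(C)C)c(OC)c3)O[C@@H]2[C@H](CO[Si](c3ccccc3)(c3ccccc3)C(C)(C)C)Oc3ccc(CCCO[Si](c4ccccc4)(c4ccccc4)C(C)(C)C)cc3OC
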